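**Retrosynthetic overview**
- The target is a tetra-ortho-substituted diaryl ether. The Ar–O–Ar bond is cut by SNAr: a ring-A phenoxide attacks a ring-B aryl fluoride flanked by ortho-CHO and ortho-CO2Bn.
- Ring A nucleophile comes from atraric acid: C5 formylation, O-benzylation, then Baeyer–Villiger oxidation to reveal the 5-OH.
- Ring B electrophile comes from 4-bromo-2-fluoro-6-methylbenzoic acid: Br→OH, benzyl ester, C5 chlorination, C3 formylation, O-benzylation.
- No ring is constructed; both benzene rings are bought intact. Order: ring A functionalised, ring B functionalised, ether union, global hydrogenolytic debenzylation.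
- The benzyl ester becomes the free CO2H in the last step while the ring-A methyl ester stays.

Assumption: the target has no stereocentre and its diaryl ether axis is not configurationally stable, so the achiral compound as drawn is the goal; atraric acid and 4-bromo-2-fluoro-6-methylbenzoic acid are taken as catalogue compounds.

**Route**

Step 1
Reactants: 1 methyl 2,4-dihydroxy-3,6-dimethylbenzoate (atraric acid)
Product: 3 methyl 5-formyl-2,4-dihydroxy-3,6-dimethylbenzoate, via alpha-chloro ether 2 (not isolated)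
Conditions: Cl2CHOMe, TiCl4, CH2Cl2, 0 °C to rt; then aq. HCl
Reagents that add atoms: dichloromethyl methyl ether COC(Cl)Cl; water O
Why: Rieche formylation (Ti-phenoxide-directed electrophilic aromatic substitution) can only occur at C5, the single free ring position, which is ortho to 4-OH and para to 2-OH, and the alpha-chloro ether hydrolyses to the aldehyde on work-up; no stereocentre is formed.

Step 2
Reactants: 3 methyl 5-formyl-2,4-dihydroxy-3,6-dimethylbenzoate
Product: 4 methyl 2,4-bis(benzyloxy)-5-formyl-3,6-dimethylbenzoate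
Conditions: BnBr (2.5 equiv), K2CO3, DMF, 60 °C
Reagents that add atoms: benzyl bromide BrCc1ccccc1
Why: Williamson ether synthesis in DMF alkylates both hydrogen-bonded phenols, while the di-ortho-substituted methyl ester and the aldehyde are inert to carbonate.

Step 3
Reactants: 4 methyl 2,4-bis(benzyloxy)-5-formyl-3,6-dimethylbenzoate
Product: 6 methyl 2,4-bis(benzyloxy)-5-hydroxy-3,6-dimethylbenzoate, via aryl formate 5 (not isolated)
Conditions: mCPBA, CH2Cl2, 0 °C to rt; then K2CO3 (cat.), MeOH, rt
Reagents that add atoms: m-chloroperoxybenzoic acid O=C(OO)c1cccc(Cl)c1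
Why: Baeyer–Villiger (Dakin-type) oxidation, in which the electron-rich aryl group with ortho- and para-alkoxy substituents migrates in preference to hydrogen, gives the formate, which mild methanolysis cleaves to the only free phenol of ring A.

Step 4
Reactants: 7 4-bromo-2-fluoro-6-methylbenzoic acid
Product: 8 2-fluoro-4-hydroxy-6-methylbenzoic acid
Conditions: Pd2(dba)3 (2 mol%), tBuXPhos (8 mol%), KOH (4 equiv), 1,4-dioxane/H2O 1:1, 100 °C; then aq. HCl
Reagents that add atoms: potassium hydroxide [K+].[OH-]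
Why: Pd-catalysed hydroxylation (Buchwald C–O coupling) replaces the unhindered bromide ipso, while the C–F bond on the carboxylate-deactivated ring is not attacked by hydroxide.

Step 5
Reactants: 8 2-fluoro-4-hydroxy-6-methylbenzoic acid
Product: 9 benzyl 2-fluoro-4-hydroxy-6-methylbenzoate
Conditions: BnBr (1.05 equiv), KHCO3 (1.05 equiv), DMF, rt to 40 °C
Reagents that add atoms: benzyl bromide BrCc1ccccc1
Why: SN2 O-alkylation of the carboxylate is chemoselective because one equivalent of bicarbonate deprotonates only the carboxylic acid and not the phenol, and alkylation at oxygen is insensitive to the ortho substituents.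

Step 6
Reactants: 9 benzyl 2-fluoro-4-hydroxy-6-methylbenzoate
Product: 10 benzyl 5-chloro-2-fluoro-4-hydroxy-6-methylbenzoate
Conditions: NCS (1.05 equiv), TsOH·H2O (10 mol%), MeCN, rt to 40 °C; chromatography
Reagents that add atoms: N-chlorosuccinimide O=C1CCC(=O)N1Cl
Why: Electrophilic aromatic chlorination ortho to the phenol is expected to favour C5 (para to F, ortho to CH3) over C3 (ortho to the inductively deactivating F), and the minor 3-chloro isomer is removed by chromatography.

Step 7
Reactants: 10 benzyl 5-chloro-2-fluoro-4-hydroxy-6-methylbenzoate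
Product: 12 benzyl 5-chloro-2-fluoro-3-formyl-4-hydroxy-6-methylbenzoate, via hydroxymethyl phenol 11 (not isolated)
Conditions: MgCl2 (2 equiv), Et3N (4 equiv), (CH2O)n (6 equiv), MeCN, reflux; then 1 M HCl
Reagents that add atoms: formaldehyde (charged as paraformaldehyde) C=O
Why: Casiraghi–Skattebøl magnesium-mediated ortho-formylation delivers formaldehyde to the only remaining position ortho to the phenol (C3), and the hydroxymethyl intermediate is oxidised in situ by hydride transfer to a second formaldehyde.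

Step 8
Reactants: 12 benzyl 5-chloro-2-fluoro-3-formyl-4-hydroxy-6-methylbenzoate
Product: 13 benzyl 4-(benzyloxy)-5-chloro-2-fluoro-3-formyl-6-methylbenzoate
Conditions: BnBr (1.3 equiv), K2CO3 (anhydrous), DMF, rt to 40 °C
Reagents that add atoms: benzyl bromide BrCc1ccccc1
Why: Williamson ether synthesis caps the acidic salicylaldehyde-type phenol, whose phenoxide would otherwise shut down the following SNAr.

Step 9
Reactants: 6 methyl 2,4-bis(benzyloxy)-5-hydroxy-3,6-dimethylbenzoate; 13 benzyl 4-(benzyloxy)-5-chloro-2-fluoro-3-formyl-6-methylbenzoate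
Product: 14 benzyl 4-(benzyloxy)-2-[4,6-bis(benzyloxy)-3-(methoxycarbonyl)-2,5-dimethylphenoxy]-5-chloro-3-formyl-6-methylbenzoate
Conditions: Cs2CO3 (1.5 equiv), DMF, 70 °C, N2
Reagents that add atoms: none
Why: Nucleophilic aromatic substitution (SNAr) by the caesium phenoxide of 6 occurs at the C–F carbon, whose Meisenheimer complex is stabilised by the ortho-CHO and ortho-CO2Bn groups; the chloride and the benzyloxy group are not at activated leaving-group positions.

Step 10
Reactants: 14 benzyl 4-(benzyloxy)-2-[4,6-bis(benzyloxy)-3-(methoxycarbonyl)-2,5-dimethylphenoxy]-5-chloro-3-formyl-6-methylbenzoate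
Product: 15 5-chloro-2-[4,6-dihydroxy-3-(methoxycarbonyl)-2,5-dimethylphenoxy]-3-formyl-4-hydroxy-6-methylbenzoic acid
Conditions: H2 (1 atm), 10% Pd/C, EtOAc, rt, stopped at 4 equiv uptake
Reagents that add atoms: none
Why: Catalytic hydrogenolysis cleaves the three benzyl ethers and the benzyl ester in one operation; in neutral ethyl acetate the hindered aryl chloride and the chelated aryl aldehyde are expected to be reduced much more slowly, and the methyl ester is untouched.

**Compound list**

1 | methyl 2,4-dihydroxy-3,6-dimethylbenzoate (atraric acid) | COC(=O)c1c(C)cc(O)c(C)c1O | starting material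
2 | methyl 5-[chloro(methoxy)methyl]-2,4-dihydroxy-3,6-dimethylbenzoate | COC(=O)c1c(C)c(C(Cl)OC)c(O)c(C)c1O | intermediate
3 | methyl 5-formyl-2,4-dihydroxy-3,6-dimethylbenzoate | COC(=O)c1c(C)c(C=O)c(O)c(C)c1O | intermediate
4 | methyl 2,4-bis(benzyloxy)-5-formyl-3,6-dimethylbenzoate | COC(=O)c1c(C)c(C=O)c(OCc2ccccc2)c(C)c1OCc1ccccc1 | intermediate
5 | methyl 2,4-bis(benzyloxy)-5-(formyloxy)-3,6-dimethylbenzoate | COC(=O)c1c(C)c(OC=O)c(OCc2ccccc2)c(C)c1OCc1ccccc1 | intermediate
6 | methyl 2,4-bis(benzyloxy)-5-hydroxy-3,6-dimethylbenzoate | COC(=O)c1c(C)c(O)c(OCc2ccccc2)c(C)c1OCc1ccccc1 | intermediate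
7 | 4-bromo-2-fluoro-6-methylbenzoic acid | Cc1cc(Br)cc(F)c1C(=O)O | starting material
8 | 2-fluoro-4-hydroxy-6-methylbenzoic acid | Cc1cc(O)cc(F)c1C(=O)O | intermediate
9 | benzyl 2-fluoro-4-hydroxy-6-methylbenzoate | Cc1cc(O)cc(F)c1C(=O)OCc1ccccc1 | intermediate
10 | benzyl 5-chloro-2-fluoro-4-hydroxy-6-methylbenzoate | Cc1c(Cl)c(O)cc(F)c1C(=O)OCc1ccccc1 | intermediate
11 | benzyl 5-chloro-2-fluoro-4-hydroxy-3-(hydroxymethyl)-6-methylbenzoate | Cc1c(Cl)c(O)c(CO)c(F)c1C(=O)OCc1ccccc1 | intermediate
12 | benzyl 5-chloro-2-fluoro-3-formyl-4-hydroxy-6-methylbenzoate | Cc1c(Cl)c(O)c(C=O)c(F)c1C(=O)OCc1ccccc1 | intermediate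
13 | benzyl 4-(benzyloxy)-5-chloro-2-fluoro-3-formyl-6-methylbenzoate | Cc1c(Cl)c(OCc2ccccc2)c(C=O)c(F)c1C(=O)OCc1ccccc1 | intermediate
14 | benzyl 4-(benzyloxy)-2-[4,6-bis(benzyloxy)-3-(methoxycarbonyl)-2,5-dimethylphenoxy]-5-chloro-3-formyl-6-methylbenzoate | COC(=O)c1c(C)c(Oc2c(C=O)c(OCc3ccccc3)c(Cl)c(C)c2C(=O)OCc2ccccc2)c(OCc2ccccc2)c(C)c1OCc1ccccc1 | intermediate
15 | 5-chloro-2-[4,6-dihydroxy-3-(methoxycarbonyl)-2,5-dimethylphenoxy]-3-formyl-4-hydroxy-6-methylbenzoic acid | COC(=O)c1c(C)c(Oc2c(C=O)c(O)c(Cl)c(C)c2C(=O)O)c(O)c(C)c1O | target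

**Totals**

Total step count: 10. Longest linear sequence: 7 steps (steps 4–10, from 7).

**Steps most likely to fail, with fallbacks**

Step 6 (regiochemistry of the chlorination; the 3-chloro isomer could be substantial). The fallback sets out from 7 and comes back at 12. It fixes the formyl group first by directed metalation, so that chlorine can afterwards enter only C5. Compound 7 is esterified (BnBr, K2CO3, DMF) to benzyl 4-bromo-2-fluoro-6-methylbenzoate F1. Magnesiation with TMPMgCl·LiCl (THF, −20 °C) at the only strongly acidified ring C–H (C3, between F and Br), then a DMF quench, gives benzyl 4-bromo-2-fluoro-3-formyl-6-methylbenzoate F2. Miyaura borylation (B2pin2, Pd(dppf)Cl2, KOAc, dioxane, 80 °C) gives benzyl 2-fluoro-3-formyl-6-methyl-4-(4,4,5,5-tetramethyl-1,3,2-dioxaborolan-2-yl)benzoate F3. Aldehyde-tolerant oxidation with N-methylmorpholine N-oxide gives benzyl 2-fluoro-3-formyl-4-hydroxy-6-methylbenzoate F4. NCS then chlorinates the single remaining ring position to give 12, and steps 8–10 follow unchanged.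

Step 7 (formylation of a deactivated, doubly flanked phenol may stall). The fallback sets out from 10 and comes back at 13. It builds the C–C bond by cross-coupling instead of electrophilic formylation. NBS brominates the only free ring position of 10 to give benzyl 3-bromo-5-chloro-2-fluoro-4-hydroxy-6-methylbenzoate F5. O-Benzylation (BnBr, K2CO3, DMF) gives benzyl 4-(benzyloxy)-3-bromo-5-chloro-2-fluoro-6-methylbenzoate F6. Suzuki–Miyaura vinylation (potassium vinyltrifluoroborate, Pd(dppf)Cl2, Cs2CO3, THF/H2O, 70 °C; C–Br reacts before C–Cl) gives benzyl 4-(benzyloxy)-5-chloro-3-ethenyl-2-fluoro-6-methylbenzoate F7. Ozonolysis (O3, CH2Cl2, −78 °C; then Me2S) gives 13 directly, so step 8 is no longer needed.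

Step 9 (SNAr between two di-ortho-substituted partners may be too slow). The fallback sets out from 3 and 13 and comes back at 15. It uses an unprotected, less hindered ring-A nucleophile and relies on thermodynamic control through Smiles rearrangement. Dakin oxidation of 3 (H2O2, aq. NaOH, 0 °C, degassed) gives methyl 2,4,5-trihydroxy-3,6-dimethylbenzoate F8. F8 and 13 are heated with Cs2CO3 (2.2 equiv) in degassed DMSO at 60–80 °C. The ester-chelated 2-OH is the least nucleophilic oxygen. Aryl ethers at O4 and O5 can interconvert through a spiro-Meisenheimer intermediate and should converge on the O5 ether, because that isomer keeps the more stabilised 4-phenoxide (para to CO2Me). The product is benzyl 4-(benzyloxy)-5-chloro-2-[4,6-dihydroxy-3-(methoxycarbonyl)-2,5-dimethylphenoxy]-3-formyl-6-methylbenzoate F9. Hydrogenolysis under the step 10 conditions (two benzyl groups) gives 15.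

**Further compounds**

F1 | step 6 | benzyl 4-bromo-2-fluoro-6-methylbenzoate | Cc1cc(Br)cc(F)c1C(=O)OCc1ccccc1
F2 | step 6 | benzyl 4-bromo-2-fluoro-3-formyl-6-methylbenzoate | Cc1cc(Br)c(C=O)c(F)c1C(=O)OCc1ccccc1
F3 | step 6 | benzyl 2-fluoro-3-formyl-6-methyl-4-(4,4,5,5-tetramethyl-1,3,2-dioxaborolan-2-yl)benzoate | Cc1cc(B2OC(C)(C)C(C)(C)O2)c(C=O)c(F)c1C(=O)OCc1ccccc1
F4 | step 6 | benzyl 2-fluoro-3-formyl-4-hydroxy-6-methylbenzoate | Cc1cc(O)c(C=O)c(F)c1C(=O)OCc1ccccc1
F5 | step 7 | benzyl 3-bromo-5-chloro-2-fluoro-4-hydroxy-6-methylbenzoate | Cc1c(Cl)c(O)c(Br)c(F)c1C(=O)OCc1ccccc1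
F6 | step 7 | benzyl 4-(benzyloxy)-3-bromo-5-chloro-2-fluoro-6-methylbenzoate | Cc1c(Cl)c(OCc2ccccc2)c(Br)c(F)c1C(=O)OCc1ccccc1
F7 | step 7 | benzyl 4-(benzyloxy)-5-chloro-3-ethenyl-2-fluoro-6-methylbenzoate | Cc1c(Cl)c(OCc2ccccc2)c(C=C)c(F)c1C(=O)OCc1ccccc1
F8 | step 9 | methyl 2,4,5-trihydroxy-3,6-dimethylbenzoate | COC(=O)c1c(C)c(O)c(O)c(C)c1O
F9 | step 9 | benzyl 4-(benzyloxy)-5-chloro-2-[4,6-dihydroxy-3-(methoxycarbonyl)-2,5-dimethylphenoxy]-3-formyl-6-methylbenzoate | COC(=O)c1c(C)c(Oc2c(C=O)c(OCc3ccccc3)c(Cl)c(C)c2C(=O)OCc2ccccc2)c(O)c(C)c1O
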